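Reagent is conserved, and it is the limiting reagent here: each unit charged is free in either phase, or sits in target or isomer, or in over-reacted product, which holds two. Put your hunch, that twice the reagent pays in proportion in target, through that balance.

- epsilon: substrate 0.62 M; reagent in the second phase 0.35 equiv; run made earlier
- flask: substrate 0.62 M; reagent in the second phase 0.700 equiv; time 10 min; volume of the second phase over the first 0.25
epsilon run (percent of the substrate charged)

| time / min | target / % | substrate / % |
|---|---|---|
| 1.00 | 9.5 | 90.9 |
| 3.00 | 18.5 | 80.2 |
| 5.00 | 20.5 | 76.9 |
| 8.00 | 19.7 | 75.3 |

(readings scatter by 0.5 percentage points)
- in the second phase: reagent in the second phase; everything else is in the first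
- charges count per volume of the first phase; a concentration in a rate is the amount of a species over the volume of its own phase; every rate counts per litre of the first phase
- the numbers in the tables scatter by 0.5 percentage points (one standard deviation)
- on the list of suspects stand: reagent in the reaction phase <-> reagent in the second phase; substrate + reagent in the reaction phase <-> target; reagent in the reaction phase + target -> over-reacted product; target <-> isomer of the product
- the earlier runs hold the two phases in the same ratio of volumes as the flask asked about
* the target standing at 10 min, as a percentage of the substrate charged
* part of the substrate charged that has reacted at 10 min

Take the last epsilon reading, in fractions of the charge. The gap, neither substrate nor target, is 5.00%; count it as over-reacted product. Free reagent is then 5.30%, and target over substrate reads 0.262. Their quotient is 4.94: call it the exchange number, target over substrate per unit of free reagent. It is coarse, a small difference of readings, and as a mass-action ratio I take it proportional to the substrate charged.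

Late in the epsilon readings the gap grew at 0.0361 min⁻¹ per unit of target. Assume this scales with the reagent charge and that target stays near its end value; the gap is then 0.419 of what reacts. Solving the balance, I commit to 43.1% reacted and 25.0% target. So no proportion.

The forecast, higher in target than mine, says 34% target and 45% reacted: “The over-reaction share is the main uncertainty”. The flask gives 24.2% target with 42.9% reacted.

    reagent in the reaction phase ⇌ reagent in the second phase, rate k1*([reagent in the reaction phase] - [reagent in the second phase]/K1) per volume of the first phase (partition coefficient = 0.528, kL = 0.0624 min⁻¹)
    substrate + reagent in the reaction phase ⇌ target (K = 7.60 L mol⁻¹, k = 8.62 L mol⁻¹ min⁻¹)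
    reagent in the reaction phase + target → over-reacted product (k = 0.869 L mol⁻¹ min⁻¹)
    target ⇌ isomer of the product (K = 0.760, k = 0.0100 min⁻¹)

Count this flask the same way, though 2.55% of its gap is isomer: free reagent 8.36%, exchange number 5.07. Now take the neighbour charged with 0.15 M of substrate, and scale the exchange number to 1.19. That neighbour ends with 69.3% substrate and 21.6% target, so by that count its gap is 9.05% and its free reagent 30.3%. The balance expects target over substrate of 0.361 there, and that neighbour shows 0.312.

(All runs are calculated with made-up constants.)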